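Numbering: the side chain runs from C1 (CH2 on the ring) to C32. Retrosynthetic cuts: quinone back to 1,4-dimethoxynaphthalene; C7–CH3 back through C7–CH2–B to C7–B; C6–C7 (union of the two halves); then C1–C2, C12–C13, C20–C21 and C28–C29.
Enabling feature: C7 is a methyl-bearing methine between two plain trimethylene runs (C4–C6 and C8–C10), and no alkene lies nearer to it than C2=C3 and C18=C19. With a pinacolboryl group in place of its methyl, C7 can pass through a planar, boron-stabilised radical. A chiral nickel catalyst can then funnel both C7 epimers of an α-chloroboronate into one configuration while it attaches the C1–C6 arm.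
Forward order: the naphthalene rings are bought (menadione) and no ring is made. The left arm comes from chloromethylation and alkyne carboalumination/cross-coupling. The right arm is joined at C12–C13 (Grignard/tosylate), C28–C29 (cuprate) and C20–C21 (allyl sulfone alkylation, desulfonylation), followed by hydroboration at C8 and insertion of C7. Then come the union at C6–C7, conversion of boron to methyl, and oxidation to the quinone.
Stereochemistry: C15 is bought in (S)-citronellyl bromide, C11 comes from an Evans allylation, and C7 from the catalyst in the union. C2=C3 comes from syn carboalumination, C22=C23 from geranyl bromide, and C18=C19 and C26=C27 from E-selective SeO2 oxidation of isopropylidene ends.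

Key step: step 19

Assumption: the sense of induction of the diamine ligand in the key step has to be fixed on a simple α-chloroboronate. Both mirror images of the ligand are commercial, and this model run settles the choice.
Remark: the CIP letter of C11 switches between R and S along the route only because the ranking of its two chains changes with the group at C7 or C8. The centre itself is never touched.

Step 1
Reactants: 1 menadione (2-methylnaphthalene-1,4-dione)
Product: 3 1,4-dimethoxy-2-methylnaphthalene, via menadiol 2 (not isolated)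
Conditions: Na2S2O4, Et2O/H2O, rt; then Me2SO4, KOH, acetone, reflux
Reagents that add atoms: dimethyl sulfate, COS(=O)(=O)OC
Why: Dithionite reduction of the quinone followed by Williamson O-methylation of both phenols masks the redox-active ring as an arene that tolerates the organometallic steps ahead.

Step 2
Reactants: 3 1,4-dimethoxy-2-methylnaphthalene
Product: 4 2-(chloromethyl)-1,4-dimethoxy-3-methylnaphthalene
Conditions: (CH2O)n, HCl (gas), AcOH, rt
Reagents that add atoms: formaldehyde (as paraformaldehyde), C=O; hydrogen chloride, Cl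
Why: Blanc chloromethylation should strike the only free position of the electron-rich ring (C3, ortho to a methoxy group) and so installs C1 of the side chain.

Step 3
Reactants: 5 5-chloropent-1-yne; 4 2-(chloromethyl)-1,4-dimethoxy-3-methylnaphthalene
Product: 7 2-[(2E)-6-chloro-3-methylhex-2-en-1-yl]-1,4-dimethoxy-3-methylnaphthalene, via alkenylalane 6 (not isolated)
Conditions: Me3Al, Cp2ZrCl2 (25 mol %), ClCH2CH2Cl, 0 °C to rt; volatiles removed; then 4, NiCl2(PPh3)2 (3 mol %)/n-BuLi (6 mol %), THF, rt
Reagents that add atoms: trimethylaluminium, C[Al](C)C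
Why: Negishi zirconium-catalysed carboalumination adds methyl and aluminium syn with aluminium at the terminal carbon, which fixes E-C2=C3, and the cross-coupling of the alkenylalane with the benzylic chloride on zerovalent nickel proceeds with retention while the primary alkyl chloride stays inert.

Step 4
Reactants: 7 2-[(2E)-6-chloro-3-methylhex-2-en-1-yl]-1,4-dimethoxy-3-methylnaphthalene
Product: 8 2-[(2E)-6-iodo-3-methylhex-2-en-1-yl]-1,4-dimethoxy-3-methylnaphthalene
Conditions: NaI, acetone, reflux
Reagents that add atoms: sodium iodide, [Na+].[I-]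
Why: The Finkelstein reaction, driven by precipitation of NaCl, gives the primary iodide needed for mild zinc insertion.

Step 5
Reactants: 9 (4S)-4-benzyl-3-propanoyl-1,3-oxazolidin-2-one; 10 allyl iodide
Product: 12 (4S)-4-benzyl-3-[(2R)-2-methylpent-4-enoyl]-1,3-oxazolidin-2-one, via sodium enolate 11 (not isolated)
Conditions: NaN(SiMe3)2, THF, −78 °C; then 10, −78 °C
Reagents that add atoms: none
Why: In the Evans alkylation the chelated Z-enolate is attacked on the face opposite the benzyl group, which sets the future C11 as 2R.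

Step 6
Reactants: 12 (4S)-4-benzyl-3-[(2R)-2-methylpent-4-enoyl]-1,3-oxazolidin-2-one
Product: 13 (2R)-2-methylpent-4-en-1-ol
Conditions: LiBH4, MeOH (1 equiv), Et2O, 0 °C
Reagents that add atoms: none
Why: Reductive cleavage of the imide by borohydride releases the primary alcohol without enolisation, so the stereocentre should be kept.

Step 7
Reactants: 13 (2R)-2-methylpent-4-en-1-ol
Product: 14 (2R)-2-methylpent-4-en-1-yl 4-toluenesulfonate
Conditions: TsCl, Et3N, DMAP (cat.), CH2Cl2, 0 °C to rt
Reagents that add atoms: 4-toluenesulfonyl chloride, Cc1ccc(cc1)S(=O)(=O)Cl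
Why: O-Sulfonylation activates C12 for substitution and does not touch the stereocentre.

Step 8
Reactants: 15 (S)-citronellyl bromide [(6S)-8-bromo-2,6-dimethyloct-2-ene]; 14 (2R)-2-methylpent-4-en-1-yl 4-toluenesulfonate
Product: 17 (4S,8R)-4,8,12-trimethyltrideca-1,11-diene, via citronellylmagnesium bromide 16 (not isolated)
Conditions: 15, Mg, THF, reflux; then 14, Li2CuCl4 (3 mol %), THF, −78 °C to rt
Reagents that add atoms: none
Why: The copper-catalysed Grignard–tosylate cross-coupling (Kochi coupling) forms C12–C13 between two primary carbons, so neither methyl-bearing centre takes part.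

Step 9
Reactants: 17 (4S,8R)-4,8,12-trimethyltrideca-1,11-diene
Product: 18 (2E,6R,10S)-2,6,10-trimethyltrideca-2,12-dien-1-ol
Conditions: SeO2 (0.1 equiv), t-BuOOH, salicylic acid (0.1 equiv), CH2Cl2, 0 °C to rt
Reagents that add atoms: tert-butyl hydroperoxide, CC(C)(C)OO (oxygen passed on through catalytic selenium dioxide, O=[Se]=O)
Why: In the Riley oxidation the ene/[2,3]-sigmatropic sequence picks the E-methyl of the electron-rich trisubstituted alkene, which makes C20 functional with E-C18=C19, while the monosubstituted alkene reacts far more slowly.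

Step 10
Reactants: 18 (2E,6R,10S)-2,6,10-trimethyltrideca-2,12-dien-1-ol
Product: 19 (2E,6R,10S)-1-bromo-2,6,10-trimethyltrideca-2,12-diene
Conditions: CBr4, PPh3, CH2Cl2, −20 °C to 0 °C
Reagents that add atoms: carbon tetrabromide, BrC(Br)(Br)Br
Why: The Appel reaction converts the primary allylic alcohol into the bromide under neutral conditions, without allylic shift or loss of alkene geometry.

Step 11
Reactants: 20 geranyl bromide [(2E)-1-bromo-3,7-dimethylocta-2,6-diene]
Product: 21 geranyl phenyl sulfone {[(2E)-3,7-dimethylocta-2,6-dien-1-yl]sulfonylbenzene}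
Conditions: PhSO2Na, DMF, rt
Reagents that add atoms: sodium benzenesulfinate, [Na+].[O-]S(=O)c1ccccc1
Why: S-Alkylation of the sulfinate by SN2 at the primary allylic carbon keeps the E alkene (future C22=C23) and installs the carbanion-stabilising helper at C21.

Step 12
Reactants: 21 geranyl phenyl sulfone
Product: 22 (2E,6E)-2,6-dimethyl-8-(phenylsulfonyl)octa-2,6-dien-1-ol
Conditions: SeO2 (0.1 equiv), t-BuOOH, salicylic acid (0.1 equiv), CH2Cl2, 0 °C to rt
Reagents that add atoms: tert-butyl hydroperoxide, CC(C)(C)OO (oxygen passed on through catalytic selenium dioxide, O=[Se]=O)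
Why: The Riley oxidation attacks the E-methyl of the remote isopropylidene end, because the alkene next to the sulfone is electronically deactivated, and so defines E-C26=C27.

Step 13
Reactants: 22 (2E,6E)-2,6-dimethyl-8-(phenylsulfonyl)octa-2,6-dien-1-ol
Product: 23 [(2E,6E)-8-bromo-3,7-dimethylocta-2,6-dien-1-yl]sulfonylbenzene
Conditions: CBr4, PPh3, CH2Cl2, −20 °C to 0 °C
Reagents that add atoms: carbon tetrabromide, BrC(Br)(Br)Br
Why: The Appel reaction runs under neutral conditions, so the acidic sulfone and both E alkenes are left alone.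

Step 14
Reactants: 23 [(2E,6E)-8-bromo-3,7-dimethylocta-2,6-dien-1-yl]sulfonylbenzene; 24 isopentylmagnesium bromide
Product: 26 [(2E,6E)-3,7,11-trimethyldodeca-2,6-dien-1-yl]sulfonylbenzene, via diisopentylcuprate 25 (not isolated)
Conditions: 24 (2.2 equiv), CuBr·SMe2 (1.1 equiv), THF, −40 °C; then 23, −78 °C
Reagents that add atoms: none
Why: In this organocuprate–allylic halide coupling, the soft and weakly basic magnesium dialkylcuprate should displace the primary allylic bromide at C28 by SN2 in THF at −78 °C faster than it deprotonates the sulfone, which adds the saturated tail C29–C32.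

Step 15
Reactants: 26 [(2E,6E)-3,7,11-trimethyldodeca-2,6-dien-1-yl]sulfonylbenzene; 19 (2E,6R,10S)-1-bromo-2,6,10-trimethyltrideca-2,12-diene
Product: 28 [(4S,8R,11E,15E,19E)-4,8,12,16,20,24-hexamethylpentacosa-1,11,15,19-tetraen-14-yl]sulfonylbenzene (both epimers at the sulfone carbon C21), via lithiated sulfone 27 (not isolated)
Conditions: n-BuLi, THF/DMPU, −78 °C; then 19, −78 °C to −20 °C
Reagents that add atoms: none
Why: α-Alkylation of the sulfone-stabilised allyl anion with the allylic bromide (Biellmann-type head-to-tail prenyl coupling) forms C20–C21 without allylic transposition in either partner.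

Step 16
Reactants: 28 C21 phenyl sulfone of the C8–C32 chain
Product: 29 (4S,8R,11E,15E,19E)-4,8,12,16,20,24-hexamethylpentacosa-1,11,15,19-tetraene
Conditions: PdCl2(dppp) (5 mol %), LiEt3BH, THF, 0 °C
Reagents that add atoms: none
Why: In the palladium-catalysed hydride desulfonylation of the allylic sulfone, ionisation gives a π-allylpalladium complex and hydride goes to the less substituted terminus C21, so C22=C23 should keep its place and E geometry and both sulfone epimers merge into one compound.

Step 17
Reactants: 29 (4S,8R,11E,15E,19E)-4,8,12,16,20,24-hexamethylpentacosa-1,11,15,19-tetraene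
Product: 30 2-[(4R,8R,11E,15E,19E)-4,8,12,16,20,24-hexamethylpentacosa-11,15,19-trien-1-yl]-4,4,5,5-tetramethyl-1,3,2-dioxaborolane
Conditions: [Ir(cod)Cl]2 (1.5 mol %), dppe (3 mol %), HBpin, CH2Cl2, rt
Reagents that add atoms: pinacolborane, CC1(C)OBOC1(C)C
Why: Iridium-catalysed hydroboration with pinacolborane takes only the monosubstituted alkene and places boron on the terminal carbon C8, while the three trisubstituted alkenes are too hindered to react.

Step 18
Reactants: 30 primary pinacol boronate (boron on C8)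
Product: 32 2-[(5S,9R,12E,16E,20E)-1-chloro-5,9,13,17,21,25-hexamethylhexacosa-12,16,20-trien-1-yl]-4,4,5,5-tetramethyl-1,3,2-dioxaborolane (both C7 epimers), via dichloromethyl boronate complex 31 (not isolated)
Conditions: CH2Cl2, n-BuLi, THF, −100 °C; then 30; then ZnCl2, −100 °C to rt
Reagents that add atoms: dichloromethane, ClCCl
Why: In the Matteson homologation LiCHCl2 adds to boron and C8 migrates with loss of chloride, which inserts C7 as a CHCl(Bpin) unit; achiral pinacol gives no control, so both epimers are expected, and the next step makes that irrelevant.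

Step 19
Reactants: 8 2-[(2E)-6-iodo-3-methylhex-2-en-1-yl]-1,4-dimethoxy-3-methylnaphthalene; 32 α-chloroboronate (both C7 epimers)
Product: 34 2-[(2E,7S,11R,15R,18E,22E,26E)-3,11,15,19,23,27,31-heptamethyl-7-(4,4,5,5-tetramethyl-1,3,2-dioxaborolan-2-yl)dotriaconta-2,18,22,26-tetraen-1-yl]-1,4-dimethoxy-3-methylnaphthalene, via alkylzinc iodide 33 (not isolated)
Conditions: 8, Zn dust (I2-activated), DMA, 40 °C; then 32, NiBr2·diglyme (10 mol %), C2-symmetric N,N'-dimethyl-1,2-diphenylethane-1,2-diamine (13 mol %, enantiomer chosen for 7S), THF/DMA, 0 °C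
Reagents that add atoms: none
Why: A diamine-bound alkylnickel species formed by transmetalation from 33 abstracts chlorine from either C7 epimer of 32 and gives one and the same planar C7 radical, stabilised by the empty p orbital of boron; the radical is captured by the chiral nickel centre and reductive elimination from trivalent nickel forms C6–C7. The closest known reaction type is the nickel/chiral 1,2-diamine-catalysed enantioconvergent Negishi alkyl–alkyl coupling of racemic α-haloboronates with primary alkylzinc halides. No ring is closed. The only new stereocentre, C7, is set by the catalyst, which tells the pinacolboryl group from the C8 chain during capture and bond formation, so both epimers of 32 should converge on 7S, while C11 and C15 lie four and eight atoms away and should neither steer the event nor suffer from it. The step needs a radical that does nothing but couple and a catalyst that touches only the C–Cl bond: the alkene nearest to C7 in 32 is C18=C19 (no small-ring cyclisation is possible), 33 is a 4-pentenyl-type reagent that does not cyclise, the trisubstituted alkenes and aryl methyl ethers are inert at 0 °C, and the quinone is masked. Reagent 33, the cheaper partner, is used in excess.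

Step 20
Reactants: 34 secondary boronate (7S)
Product: 37 primary alcohol (34 carrying CH2OH in place of the boryl group; 7S,11S,15R), via chloromethyl boronate complex 35 (not isolated), via homologated boronic ester 36 (not isolated)
Conditions: BrCH2Cl, n-BuLi, THF, −78 °C to rt; then H2O2, aq. NaOH, 0 °C
Reagents that add atoms: bromochloromethane, ClCBr; hydrogen peroxide, OO
Why: In the Matteson one-carbon homologation C7 migrates from boron to the CH2Cl carbon with retention, which brings in the carbon of the C7 methyl group, and basic peroxide oxidises the primary C–B bond without touching unactivated alkenes.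

Step 21
Reactants: 37 primary alcohol
Product: 38 primary tosylate (37 as its 4-toluenesulfonate; 7S,11S,15R)
Conditions: TsCl, Et3N, DMAP (cat.), CH2Cl2, 0 °C to rt
Reagents that add atoms: 4-toluenesulfonyl chloride, Cc1ccc(cc1)S(=O)(=O)Cl
Why: O-Sulfonylation of the unhindered primary alcohol prepares the hydride displacement and leaves C7 untouched.

Step 22
Reactants: 38 primary tosylate
Product: 39 1,4-dimethoxy-2-methyl-3-[(2E,7S,11R,15R,18E,22E,26E)-3,7,11,15,19,23,27,31-octamethyldotriaconta-2,18,22,26-tetraen-1-yl]naphthalene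
Conditions: LiEt3BH, THF, 0 °C to rt
Reagents that add atoms: none
Why: SN2 displacement of a primary tosylate by triethylborohydride turns CH2OTs into the C7 methyl group, while alkenes and aryl ethers are inert at this temperature.

Step 23
Reactants: 39 hydroquinone dimethyl ether
Product: 40 2-methyl-3-[(2E,7S,11R,15R,18E,22E,26E)-3,7,11,15,19,23,27,31-octamethyldotriaconta-2,18,22,26-tetraen-1-yl]naphthalene-1,4-dione
Conditions: (NH4)2Ce(NO3)6, MeCN/CH2Cl2/H2O, 0 °C
Reagents that add atoms: water, O
Why: Oxidative demethylation of the 1,4-dimethoxyarene by tetravalent cerium, the standard unmasking of prenylated naphthoquinones, is fast at 0 °C and leaves isolated trisubstituted alkenes and the stereocentres alone.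

Compound list
1 | menadione (2-methylnaphthalene-1,4-dione) | CC1=CC(=O)c2ccccc2C1=O | starting material
2 | menadiol (2-methylnaphthalene-1,4-diol) | Cc1cc(O)c2ccccc2c1O | intermediate
3 | 1,4-dimethoxy-2-methylnaphthalene | COc1cc(C)c(OC)c2ccccc12 | intermediate
4 | 2-(chloromethyl)-1,4-dimethoxy-3-methylnaphthalene | COc1c(C)c(CCl)c(OC)c2ccccc12 | intermediate
5 | 5-chloropent-1-yne | C#CCCCCl | starting material
6 | [(1E)-5-chloro-2-methylpent-1-en-1-yl]dimethylalane | C[Al](C)/C=C(\C)CCCCl | intermediate
7 | 2-[(2E)-6-chloro-3-methylhex-2-en-1-yl]-1,4-dimethoxy-3-methylnaphthalene | COc1c(C)c(C/C=C(\C)CCCCl)c(OC)c2ccccc12 | intermediate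
8 | 2-[(2E)-6-iodo-3-methylhex-2-en-1-yl]-1,4-dimethoxy-3-methylnaphthalene | COc1c(C)c(C/C=C(\C)CCCI)c(OC)c2ccccc12 | intermediate
9 | (4S)-4-benzyl-3-propanoyl-1,3-oxazolidin-2-one | CCC(=O)N1[C@@H](Cc2ccccc2)COC1=O | starting material
10 | allyl iodide (3-iodoprop-1-ene) | C=CCI | starting material
11 | sodium (Z)-enolate of 9 | [Na+].C/C=C(\[O-])N1[C@@H](Cc2ccccc2)COC1=O | intermediate
12 | (4S)-4-benzyl-3-[(2R)-2-methylpent-4-enoyl]-1,3-oxazolidin-2-one | C=CC[C@@H](C)C(=O)N1[C@@H](Cc2ccccc2)COC1=O | intermediate
13 | (2R)-2-methylpent-4-en-1-ol | C=CC[C@@H](C)CO | intermediate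
14 | (2R)-2-methylpent-4-en-1-yl 4-toluenesulfonate | C=CC[C@@H](C)COS(=O)(=O)c1ccc(C)cc1 | intermediate
15 | (S)-citronellyl bromide, (6S)-8-bromo-2,6-dimethyloct-2-ene | BrCC[C@@H](C)CCC=C(C)C | starting material
16 | (S)-citronellylmagnesium bromide | Br[Mg]CC[C@@H](C)CCC=C(C)C | intermediate
17 | (4S,8R)-4,8,12-trimethyltrideca-1,11-diene (C8–C20) | C=CC[C@@H](C)CCC[C@@H](C)CCC=C(C)C | intermediate
18 | (2E,6R,10S)-2,6,10-trimethyltrideca-2,12-dien-1-ol | C=CC[C@@H](C)CCC[C@@H](C)CC/C=C(\C)CO | intermediate
19 | (2E,6R,10S)-1-bromo-2,6,10-trimethyltrideca-2,12-diene | C=CC[C@@H](C)CCC[C@@H](C)CC/C=C(\C)CBr | intermediate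
20 | geranyl bromide, (2E)-1-bromo-3,7-dimethylocta-2,6-diene | BrC/C=C(\C)CCC=C(C)C | starting material
21 | geranyl phenyl sulfone | O=S(=O)(C/C=C(\C)CCC=C(C)C)c1ccccc1 | intermediate
22 | (2E,6E)-2,6-dimethyl-8-(phenylsulfonyl)octa-2,6-dien-1-ol | O=S(=O)(C/C=C(\C)CC/C=C(\C)CO)c1ccccc1 | intermediate
23 | [(2E,6E)-8-bromo-3,7-dimethylocta-2,6-dien-1-yl]sulfonylbenzene | O=S(=O)(C/C=C(\C)CC/C=C(\C)CBr)c1ccccc1 | intermediate
24 | isopentylmagnesium bromide | CC(C)CC[Mg]Br | starting material
25 | bromomagnesium diisopentylcuprate | [Mg+2].[Br-].CC(C)CC[Cu-]CCC(C)C | intermediate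
26 | [(2E,6E)-3,7,11-trimethyldodeca-2,6-dien-1-yl]sulfonylbenzene (C21–C32) | O=S(=O)(C/C=C(\C)CC/C=C(\C)CCCC(C)C)c1ccccc1 | intermediate
27 | α-lithio derivative of 26 | [Li]C(/C=C(\C)CC/C=C(\C)CCCC(C)C)S(=O)(=O)c1ccccc1 | intermediate
28 | [(4S,8R,11E,15E,19E)-4,8,12,16,20,24-hexamethylpentacosa-1,11,15,19-tetraen-14-yl]sulfonylbenzene, both epimers at the sulfone carbon | C=CC[C@@H](C)CCC[C@@H](C)CC/C=C(\C)CC(/C=C(\C)CC/C=C(\C)CCCC(C)C)S(=O)(=O)c1ccccc1 | intermediate
29 | (4S,8R,11E,15E,19E)-4,8,12,16,20,24-hexamethylpentacosa-1,11,15,19-tetraene (C8–C32) | C=CC[C@@H](C)CCC[C@@H](C)CC/C=C(\C)CC/C=C(\C)CC/C=C(\C)CCCC(C)C | intermediate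
30 | 2-[(4R,8R,11E,15E,19E)-4,8,12,16,20,24-hexamethylpentacosa-11,15,19-trien-1-yl]-4,4,5,5-tetramethyl-1,3,2-dioxaborolane | CC1(C)OB(CCC[C@@H](C)CCC[C@@H](C)CC/C=C(\C)CC/C=C(\C)CC/C=C(\C)CCCC(C)C)OC1(C)C | intermediate
31 | lithium dichloromethyl boronate complex of 30 | [Li+].CC1(C)O[B-](C(Cl)Cl)(CCC[C@@H](C)CCC[C@@H](C)CC/C=C(\C)CC/C=C(\C)CC/C=C(\C)CCCC(C)C)OC1(C)C | intermediate
32 | 2-[(5S,9R,12E,16E,20E)-1-chloro-5,9,13,17,21,25-hexamethylhexacosa-12,16,20-trien-1-yl]-4,4,5,5-tetramethyl-1,3,2-dioxaborolane, both C7 epimers | CC1(C)OB(C(Cl)CCC[C@@H](C)CCC[C@@H](C)CC/C=C(\C)CC/C=C(\C)CC/C=C(\C)CCCC(C)C)OC1(C)C | intermediate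
33 | [(4E)-6-(1,4-dimethoxy-3-methylnaphthalen-2-yl)-4-methylhex-4-en-1-yl]zinc iodide | COc1c(C)c(C/C=C(\C)CCC[Zn]I)c(OC)c2ccccc12 | intermediate
34 | (7S,11R,15R)-C7 pinacol boronate of the full chain on the dimethoxynaphthalene | COc1c(C)c(C/C=C(\C)CCC[C@@H](B3OC(C)(C)C(C)(C)O3)CCC[C@@H](C)CCC[C@@H](C)CC/C=C(\C)CC/C=C(\C)CC/C=C(\C)CCCC(C)C)c(OC)c2ccccc12 | intermediate
35 | lithium chloromethyl boronate complex of 34 | [Li+].COc1c(C)c(C/C=C(\C)CCC[C@@H]([B-]3(CCl)OC(C)(C)C(C)(C)O3)CCC[C@@H](C)CCC[C@@H](C)CC/C=C(\C)CC/C=C(\C)CC/C=C(\C)CCCC(C)C)c(OC)c2ccccc12 | intermediate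
36 | (7S,11S,15R)-C7-CH2Bpin homologue of 34 | COc1c(C)c(C/C=C(\C)CCC[C@@H](CB3OC(C)(C)C(C)(C)O3)CCC[C@@H](C)CCC[C@@H](C)CC/C=C(\C)CC/C=C(\C)CC/C=C(\C)CCCC(C)C)c(OC)c2ccccc12 | intermediate
37 | (7S,11S,15R)-C7-hydroxymethyl compound | COc1c(C)c(C/C=C(\C)CCC[C@@H](CO)CCC[C@@H](C)CCC[C@@H](C)CC/C=C(\C)CC/C=C(\C)CC/C=C(\C)CCCC(C)C)c(OC)c2ccccc12 | intermediate
38 | 4-toluenesulfonate of 37 (7S,11S,15R) | COc1c(C)c(C/C=C(\C)CCC[C@@H](COS(=O)(=O)c3ccc(C)cc3)CCC[C@@H](C)CCC[C@@H](C)CC/C=C(\C)CC/C=C(\C)CC/C=C(\C)CCCC(C)C)c(OC)c2ccccc12 | intermediate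
39 | 1,4-dimethoxy-2-methyl-3-[(2E,7S,11R,15R,18E,22E,26E)-3,7,11,15,19,23,27,31-octamethyldotriaconta-2,18,22,26-tetraen-1-yl]naphthalene | COc1c(C)c(C/C=C(\C)CCC[C@@H](C)CCC[C@@H](C)CCC[C@@H](C)CC/C=C(\C)CC/C=C(\C)CC/C=C(\C)CCCC(C)C)c(OC)c2ccccc12 | intermediate
40 | 2-methyl-3-[(2E,7S,11R,15R,18E,22E,26E)-3,7,11,15,19,23,27,31-octamethyldotriaconta-2,18,22,26-tetraen-1-yl]naphthalene-1,4-dione | CC1=C(C/C=C(\C)CCC[C@@H](C)CCC[C@@H](C)CCC[C@@H](C)CC/C=C(\C)CC/C=C(\C)CC/C=C(\C)CCCC(C)C)C(=O)c2ccccc2C1=O | target

Total step count: 23. Longest linear sequence: 15 steps (from 9 through steps 5–10 and 15–23).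

Steps most likely to fail

Step 19. What may go wrong: facial control by the catalyst at C7 may be weak with two very long lipophilic partners. Radical capture may also be slow, so that hydrodechlorination and homocoupling of the zinc reagent take over. The fallback replaces radical catalysis by a stoichiometric chiral director and a polar, stereospecific 1,2-metallate shift (Matteson asymmetric homologation), and it forms the same C6–C7 bond. It sets out from 30 and 7 and comes back to the route at 37.
- The pinacol ester of 30 is cleaved (NaIO4, NH4OAc, acetone/H2O) to the boronic acid F1.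
- F1 is esterified with (1S,2S)-1,2-dicyclohexylethane-1,2-diol (MgSO4, Et2O) to the chiral boronate F2.
- LiCHCl2 and ZnCl2 (THF, −100 °C to rt) should give, under control of the C2-symmetric diol, the (αR)-chloroboronate F3.
- Chloride 7 is converted with Mg in THF into the Grignard reagent F4. F4 adds to the boron of F3, and on warming C6 migrates with inversion at C7 to give the (7S) secondary boronate F5.
- The conditions of step 20 then lead through the homologated boronate F6 to 37.

Step 14. What may go wrong: the organometallic reagent may deprotonate the acidic allylic sulfone, which is followed by self-alkylation of the bromo sulfone. Attack may also occur at the γ-carbon C26 instead of C28. In the fallback the saturated tail is attached last, when no sulfone is left. It sets out from 22 and 19 and comes back at 29.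
- 22 is doubly deprotonated (n-BuLi, 2 equiv, THF/DMPU, −78 °C) to the dilithio species F7.
- The carbanion of F7 is alkylated by 19 to give the coupled hydroxy sulfone F8.
- PdCl2(dppp)/LiEt3BH removes the sulfone and gives the allylic alcohol F9.
- The Appel reaction gives the allylic bromide F10.
- 24 with catalytic Li2CuCl4 (THF, −78 °C, fast addition) displaces the bromide at C28 and gives 29.

Step 16. What may go wrong: a palladium hydride may move the terminal C8=C9 alkene inward during the desulfonylation, which would spoil the site of borylation. The fallback changes the order of events, so that the terminal alkene no longer exists when hydride and palladium meet. It sets out from 28 and comes back at 30.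
- 28 is hydroborated under the conditions of step 17 to the boronate sulfone F11.
- The allylic sulfone of F11 is then removed with PdCl2(dppp)/LiEt3BH. The weakly Lewis-acidic pinacol boronate should not take hydride away from triethylborane, so 30 results.

Further compounds
F1 | step 19 | [(4R,8R,11E,15E,19E)-4,8,12,16,20,24-hexamethylpentacosa-11,15,19-trien-1-yl]boronic acid | OB(O)CCC[C@@H](C)CCC[C@@H](C)CC/C=C(\C)CC/C=C(\C)CC/C=C(\C)CCCC(C)C
F2 | step 19 | (4S,5S)-4,5-dicyclohexyl-1,3,2-dioxaborolane ester of F1 | C(CC[C@@H](C)CCC[C@@H](C)CC/C=C(\C)CC/C=C(\C)CC/C=C(\C)CCCC(C)C)B1O[C@@H](C2CCCCC2)[C@H](C2CCCCC2)O1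
F3 | step 19 | (αR)-chloroboronate (C7 chloride, dicyclohexylethanediol ester) | Cl[C@H](B1O[C@@H](C2CCCCC2)[C@H](C2CCCCC2)O1)CCC[C@@H](C)CCC[C@@H](C)CC/C=C(\C)CC/C=C(\C)CC/C=C(\C)CCCC(C)C
F4 | step 19 | [(4E)-6-(1,4-dimethoxy-3-methylnaphthalen-2-yl)-4-methylhex-4-en-1-yl]magnesium chloride | COc1c(C)c(C/C=C(\C)CCC[Mg]Cl)c(OC)c2ccccc12
F5 | step 19 | (7S) secondary boronate, dicyclohexylethanediol ester analogue of 34 | COc1c(C)c(C/C=C(\C)CCC[C@@H](B3O[C@@H](C4CCCCC4)[C@H](C4CCCCC4)O3)CCC[C@@H](C)CCC[C@@H](C)CC/C=C(\C)CC/C=C(\C)CC/C=C(\C)CCCC(C)C)c(OC)c2ccccc12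
F6 | step 19 | homologated C7-CH2 boronate, dicyclohexylethanediol ester analogue of 36 | COc1c(C)c(C/C=C(\C)CCC[C@@H](CB3O[C@@H](C4CCCCC4)[C@H](C4CCCCC4)O3)CCC[C@@H](C)CCC[C@@H](C)CC/C=C(\C)CC/C=C(\C)CC/C=C(\C)CCCC(C)C)c(OC)c2ccccc12
F7 | step 14 | O,C-dilithio derivative of 22 | [Li]C(/C=C(\C)CC/C=C(\C)CO[Li])S(=O)(=O)c1ccccc1
F8 | step 14 | coupled hydroxy sulfone (C8–C28 chain, PhSO2 at C21, OH at C28), both sulfone epimers | C=CC[C@@H](C)CCC[C@@H](C)CC/C=C(\C)CC(/C=C(\C)CC/C=C(\C)CO)S(=O)(=O)c1ccccc1
F9 | step 14 | (2E,6E,10E,14R,18S)-2,6,10,14,18-pentamethylhenicosa-2,6,10,20-tetraen-1-ol | C=CC[C@@H](C)CCC[C@@H](C)CC/C=C(\C)CC/C=C(\C)CC/C=C(\C)CO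
F10 | step 14 | (2E,6E,10E,14R,18S)-1-bromo-2,6,10,14,18-pentamethylhenicosa-2,6,10,20-tetraene | C=CC[C@@H](C)CCC[C@@H](C)CC/C=C(\C)CC/C=C(\C)CC/C=C(\C)CBr
F11 | step 16 | C8 pinacol boronate of 28 (PhSO2 still at C21), both sulfone epimers | CC1(C)OB(CCC[C@@H](C)CCC[C@@H](C)CC/C=C(\C)CC(/C=C(\C)CC/C=C(\C)CCCC(C)C)S(=O)(=O)c2ccccc2)OC1(C)C
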